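0.600 parts of side product per part of target: that is what the last two readings of the gamma run give together, and I call it the split, the selectivity factor between the two ways out of starting material.

all flasks: starting material 0.23 M; partner 0.575 M
- gamma: capture agent 4.6 mM; protic impurity 0.0057 M; run made earlier
- flask: capture agent 4.60 mM; protic impurity 0.0115 M; time 1.5 h

gamma run (percent of the starting material charged)

| time / min | side product / % | target / % |
|---|---|---|
| 1.33 | 32 | 46 |
| 2.50 | 31 | 52 |
| 5.00 | 32 | 56 |
| 10.0 | 34 | 59 |
| 20.0 | 38 | 61 |

(scatter of a reading: 1.5 percentage points)

- what was read earlier has a scatter of 1.5 percentage points, one standard deviation
- steps that have been proposed: capture agent + intermediate B -> trapped intermediate; starting material + partner <-> intermediate B; intermediate A -> target; starting material -> intermediate A; partner + protic impurity -> quenched reagent; starting material + partner -> side product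
- no earlier run changes the charge of protic impurity; that part of a forecast is a guess

- share of side product in side product plus target at 1.0 s
- share of side product in side product plus target at 1.5 h

Starting material with partner gives side product; starting material by itself gives intermediate A, which goes on to target. When I divide the first rate by the second, time and starting material drop out, so in these proposed steps the split follows the partner present. Suppose the protic impurity in the new flask takes its own amount of partner, a guess since no run changed it. The split is then 0.594, and the share at 1.5 h is 37.3%.

But target lags behind the split while intermediate A has still to pass on, so how long does A last? At 1.33 min in the gamma run, the side product read calls for 53.3% of target, yet 46% is read, so about 7.33% still sits as A. At 2.50 min the gap lies within the scatter. Target gains 6 percentage points between those readings, which gives a rough lifetime of 0.715 min. The early time 1.0 s is far shorter than that, so in the new flask target stands to side product as 0.0196, and the share is 98.1%.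

The forecast gives 97.5% and 38.5%, and says the extra impurity “should barely matter”. The new flask gives 97.5% and 37.0%.

    capture agent + intermediate B → trapped intermediate (k = 1.98 M⁻¹ s⁻¹)
    starting material + partner ⇌ intermediate B (K = 14.1 M⁻¹, k = 0.0316 M⁻¹ s⁻¹)
    intermediate A → target (k = 0.0337 s⁻¹)
    starting material → intermediate A (k = 0.0462 s⁻¹)
    partner + protic impurity → quenched reagent (k = 3.34 M⁻¹ s⁻¹)
    starting material + partner → side product (k = 0.0543 M⁻¹ s⁻¹)

At 0.00289 h in the new flask, starting material goes 1.7 times as fast into intermediate A as into side product; the inverse, 0.581, stands beside my split of 0.594. The new flask ends with 36.3% side product and 61.7% target.

In the neighbour flask with 2.3 M of partner, the split becomes 2.41, a share of 70.7%. The computed neighbour gives 71.9%, with target down to 27.6%.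

Readings and results are calculated for an exercise, noise included.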